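In this closed, stirred vessel, monomers join end to end, and I want the average chain length N at the end of dawn and of summer.

| flask | first end groups | second end groups | one-sided end groups | protic impurity | remark | time |
|---|---|---|---|---|---|---|
| eta | 0.27 M | 1 equiv | 5.4 mM | 0.012 M | run made earlier |  |
| theta | 0.27 M | 1 equiv | 5.4 mM | 0.027 M | run made earlier |  |
| dawn | 0.27 M | 1.00 equiv | 5.40 mM | 0.0135 M |  | 3.0 min |
| summer | 0.27 M | 1.00 equiv | 5.40 mM | 0.0400 M |  | 3.0 min |

| eta: time / s | eta: links / % | theta: time / s | theta: links / % |
|---|---|---|---|
| 15.0 | 10 | 10.0 | 9 |
| 40.0 | 32 | 25.0 | 19 |
| 80.0 | 46 | 50.0 | 35 |
| 120 | 56 | 120 | 51 |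

(scatter of a reading: 2 percentage points)

- each monomer carries two end groups and one-sided end groups one, which caps an end: a chain counts once for every two ends that are left, dead ends included; the units are half of the end groups of the two monomers charged

1. which of the two ends with the longer chains by the average number of monomer units in a chain (unreacted monomers counted as chains of one) ("neither" if they lie within 10%) (dawn / summer / neither)
2. average number of monomer units in a chain (unreacted monomers counted as chains of one) at the end, dawn
3. average number of monomer units in a chain (unreacted monomers counted as chains of one) at the end, summer

How fast does N grow? With p the links as a fraction of the first end groups charged, N = 1/(1 − p), and second-order step growth from equal ends, with no way back, makes N climb on a straight line, N = 1 + t/τ, with τ a time constant. Eta's last reading gives τ = 94.3 s, and theta, with 2.25 times the impurity, gives 92.9 s at 50.0 s but 115 s at 120 s. So one line for both is rough; I take eta's τ as a reading, which puts dawn and summer near 2.91.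

How far can N go? As a worst case, I let each impurity molecule and each one-sided end spoil an end of the same kind, making that kind the limiting reagent. Since dead ends still count, the ceiling is N_c = cA/(cH + cS): 14.3 for dawn, 5.95 for summer.

When does control change hands? Summer's line meets its ceiling at 7.77 min; this crossing time, t× = τ(N_c − 1), marks the passage from clock to imbalance. Summer's crossing comes later than the reading, and dawn's lies at 20.9 min, so both flasks still run on the same clock, and I commit to "neither".

The forecast differs: 2.72 for dawn, 2.43 for summer, answer dawn, though it too says “time limits the length more than imbalance does”.

The flask gives 2.61 for dawn and 2.46 for summer, so the answer is neither.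

    first end groups + second end groups ⇌ links (K = 140 M⁻¹, k = 0.0380 M⁻¹ s⁻¹)
    first end groups + one-sided end groups → capped ends (k = 4.20 M⁻¹ s⁻¹)
    second end groups + protic impurity → quenched reagent (k = 0.0460 M⁻¹ s⁻¹)

Both lengths lie below my 2.91, and their ratio, 1.06, stays inside the margin of 10%, at a reading earlier than summer's 7.77 min. Summer's neighbour with 2.50 equiv of second end groups has a ceiling, reckoned from its excess of second end groups, of 2.33 and, taking the same τ as a rough clock, a crossing at 2.10 min, earlier than its reading; it ends at 2.11. Neither dawn nor summer has come to rest at 3.0 min: links stand at 61.6% and 59.4%, and by 30.0 min they reach 81.7% and 76.4%. Past the crossing the two part, with dawn at 5.47 and summer at 4.23, a ratio of 1.29.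

The data come from a simulation for an exercise, noise included.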